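Ring B is built de novo: one Diels–Alder benzannulation makes the two C–C bonds on either side of its adjacent lactone-carbonyl and lactol-bearing carbons. The step exploits the pattern on the other four ring B carbons, which carry in sequence the diaryl-ether oxygen, the depside oxygen, a methyl and a phenol. That pattern is a 4-aryloxy-1-methoxy-2-methyl-1,3-bis(silyloxy)diene, which takes up an acetylenic ester bearing a masked aldehyde. The hindered diaryl ether is therefore made earlier as a plain alkyl aryl ether, by alkylating the ring A salicylate with a bromo keto ester. Depsidone lactonisation, lactol release and an enzymatic dynamic resolution complete the route.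

Key step: step 12

Assumption: the lactol carbon (R in the target by CIP analysis) epimerises by ring–chain tautomerism in protic, acidic or basic media and is taken to hold its configuration in dry, neutral, aprotic solution at or below 5 °C; the lipase of steps 16 and 17 is taken to be one whose fast-reacting enantiomer is (R), found by screening commercial lipases.

Step 1
Reactants: 1 creosol (2-methoxy-4-methylphenol)
Product: 2 2-hydroxy-3-methoxy-5-methylbenzaldehyde
Conditions: (CH2O)n, MgCl2, Et3N, MeCN, reflux; aq. HCl work-up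
Reagents that add atoms: paraformaldehyde (as formaldehyde), C=O
Why: Magnesium phenoxide-directed ortho-formylation (Casiraghi–Skattebøl) can only attack C-6, the single free position ortho to the hydroxyl, because the para position carries the methyl group.

Step 2
Reactants: 2 2-hydroxy-3-methoxy-5-methylbenzaldehyde
Product: 3 2-(benzyloxy)-3-methoxy-5-methylbenzaldehyde
Conditions: BnBr, K2CO3, DMF, rt
Reagents that add atoms: benzyl bromide, BrCc1ccccc1
Why: Williamson ether synthesis protects the hydroxyl that ends as the free ring A phenol, as a group that later leaves by hydrogenolysis together with the benzyl ester.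

Step 3
Reactants: 3 2-(benzyloxy)-3-methoxy-5-methylbenzaldehyde
Product: 5 2-(benzyloxy)-3-methoxy-5-methylphenol, via aryl formate 4 (not isolated)
Conditions: mCPBA, CH2Cl2, 0 °C to rt; then cat. K2CO3, MeOH, rt
Reagents that add atoms: mCPBA, OOC(=O)c1cccc(Cl)c1
Why: Baeyer–Villiger oxidation of an electron-rich ortho-alkoxybenzaldehyde proceeds with aryl migration to the formate, and mild methanolysis then frees the phenol that becomes the diaryl ether oxygen.

Step 4
Reactants: 5 2-(benzyloxy)-3-methoxy-5-methylphenol
Product: 6 3-(benzyloxy)-2-hydroxy-4-methoxy-6-methylbenzaldehyde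
Conditions: (CH2O)n, MgCl2, Et3N, THF, reflux; aq. HCl work-up
Reagents that add atoms: paraformaldehyde (as formaldehyde), C=O
Why: The same magnesium-mediated ortho-formylation is regiospecific, since the only unsubstituted position ortho to the new hydroxyl is the one next to the methyl group.

Step 5
Reactants: 6 3-(benzyloxy)-2-hydroxy-4-methoxy-6-methylbenzaldehyde
Product: 7 3-(benzyloxy)-2-hydroxy-4-methoxy-6-methylbenzoic acid
Conditions: NaClO2, NaH2PO4, 2-methyl-2-butene, t-BuOH/H2O, 0 °C to rt
Reagents that add atoms: sodium chlorite, [Na+].[O-]Cl=O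
Why: Pinnick oxidation converts the aldehyde into the acid under buffered conditions while excess 2-methyl-2-butene traps hypochlorous acid, so the electron-rich ring should not be chlorinated.

Step 6
Reactants: 7 3-(benzyloxy)-2-hydroxy-4-methoxy-6-methylbenzoic acid
Product: 8 benzyl 3-(benzyloxy)-2-hydroxy-4-methoxy-6-methylbenzoate
Conditions: BnBr, KHCO3, DMF, rt
Reagents that add atoms: benzyl bromide, BrCc1ccccc1
Why: With the weak base KHCO3 only the carboxylate is alkylated (SN2 esterification), and the hydrogen-bonded salicylate hydroxyl stays free for the etherification.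

Step 7
Reactants: 9 methyl 2-methyl-3-oxobutanoate
Product: 11 methyl 4-bromo-2-methyl-3-oxobutanoate (racemic), via 2-bromo isomer 10 (not isolated)
Conditions: Br2, CHCl3, 0 °C to rt, 16 h
Reagents that add atoms: bromine, BrBr
Why: Electrophilic bromination gives first the 2-bromo keto ester, which hydrogen bromide equilibrates by reversible enol bromination to the favoured 4-bromo isomer, the known behaviour of 2-alkylacetoacetates.

Step 8
Reactants: 8 benzyl 3-(benzyloxy)-2-hydroxy-4-methoxy-6-methylbenzoate; 11 methyl 4-bromo-2-methyl-3-oxobutanoate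
Product: 12 benzyl 3-(benzyloxy)-4-methoxy-2-(4-methoxy-3-methyl-2,4-dioxobutoxy)-6-methylbenzoate
Conditions: K2CO3, acetone, 0 °C to rt, slow addition of 11
Reagents that add atoms: none
Why: SN2 displacement of the reactive alpha-bromo ketone by the salicylate phenoxide (Williamson etherification) forms the future diaryl ether C–O bond while it is still an unhindered alkyl aryl ether, and the twisted di-ortho-substituted benzyl ester is a poor partner for a competing Dieckmann closure.

Step 9
Reactants: 12 benzyl 3-(benzyloxy)-4-methoxy-2-(4-methoxy-3-methyl-2,4-dioxobutoxy)-6-methylbenzoate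
Product: 13 benzyl 3-(benzyloxy)-4-methoxy-2-{[4-methoxy-3-methyl-4-oxo-2-(trimethylsilyloxy)but-2-en-1-yl]oxy}-6-methylbenzoate
Conditions: TMSCl, Et3N, toluene, rt; filtration under argon
Reagents that add atoms: chlorotrimethylsilane, C[Si](C)(C)Cl
Why: Amine-mediated enolisation of the 1,3-dicarbonyl unit and O-silylation give the conjugated 3-silyloxy enoate, the first stage of the standard two-stage preparation of 1,3-bis(silyloxy)dienes.

Step 10
Reactants: 13 benzyl 3-(benzyloxy)-4-methoxy-2-{[4-methoxy-3-methyl-4-oxo-2-(trimethylsilyloxy)but-2-en-1-yl]oxy}-6-methylbenzoate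
Product: 15 benzyl 3-(benzyloxy)-4-methoxy-2-{[4-methoxy-3-methyl-2,4-bis(trimethylsilyloxy)buta-1,3-dien-1-yl]oxy}-6-methylbenzoate, via lithium dienolate 14 (not isolated)
Conditions: LiN(i-Pr)2 (LDA, 1.1 equiv), THF, −78 °C; then TMSCl, −78 to 0 °C
Reagents that add atoms: chlorotrimethylsilane, C[Si](C)(C)Cl
Why: Kinetic gamma-deprotonation of the vinylogous ester at the doubly activated OCH2 group and O-silylation of the dienolate give the bis(silyloxy)diene, as established for dienes from 4-aryloxyacetoacetates, and the low temperature and single equivalent of base are meant to spare the ring A methyl and benzyl ester.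

Step 11
Reactants: 16 3,3-diethoxyprop-1-yne
Product: 18 tert-butyl 4,4-diethoxybut-2-ynoate, via lithium acetylide 17 (not isolated)
Conditions: n-BuLi, THF, −78 °C; then Boc2O, −78 °C to rt
Reagents that add atoms: di-tert-butyl dicarbonate, CC(C)(C)OC(=O)OC(=O)OC(C)(C)C
Why: Acylation of the lithium acetylide with Boc2O gives the tert-butyl ynoate, an ester chosen so that a single acid treatment later frees the ring B carboxyl and aldehyde together.

Step 12
Reactants: 15 benzyl 3-(benzyloxy)-4-methoxy-2-{[4-methoxy-3-methyl-2,4-bis(trimethylsilyloxy)buta-1,3-dien-1-yl]oxy}-6-methylbenzoate; 18 tert-butyl 4,4-diethoxybut-2-ynoate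
Product: 21 benzyl 3-(benzyloxy)-2-[3-(tert-butoxycarbonyl)-2-(diethoxymethyl)-4,6-dihydroxy-5-methylphenoxy]-4-methoxy-6-methylbenzoate, via cycloadduct 19 (not isolated), via bis(trimethylsilyl) ether 20 (not isolated)
Conditions: toluene, 110 °C, sealed tube, argon; then Bu4NF, AcOH, THF, 0 °C
Reagents that add atoms: none
Why: The electron-rich diene 15 and the electron-poor ynoate 18 should combine in a thermal, strongly asynchronous Diels–Alder reaction, the established benzannulation of 1-alkoxy-1,3-bis(silyloxy)dienes with acetylenic esters to resorcinol esters. Ring B closes in a six-membered [4+2] mode through two new C–C bonds, diene C-4 to the acetal-bearing alkyne carbon and diene C-1 to the ester-bearing one. Cyclohexa-1,4-diene 19 has no hydrogen placed for loss of the aryloxy group, so it should aromatise by 1,4-elimination of methanol from the mixed ketal carbon and the aryloxy-bearing CH to give 20. Both sp3 centres of 19 disappear on aromatisation, so no stereocentre needs control. The selectivity needed is regiochemical and is secured by polarity: the diene end bearing the aryloxy group is the electron-rich end of the vinylogous ketene acetal and attacks the ynoate beta-carbon, so closure at the ketene acetal carbon puts the ester ortho to the phenol it creates and the acetal beside the ether carbon. Buffered fluoride then removes both aryl silyl ethers without touching the acetal or the tert-butyl ester.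

Step 13
Reactants: 21 benzyl 3-(benzyloxy)-2-[3-(tert-butoxycarbonyl)-2-(diethoxymethyl)-4,6-dihydroxy-5-methylphenoxy]-4-methoxy-6-methylbenzoate
Product: 22 2-[3-(tert-butoxycarbonyl)-2-(diethoxymethyl)-4,6-dihydroxy-5-methylphenoxy]-3-hydroxy-4-methoxy-6-methylbenzoic acid
Conditions: H2 (1 atm), 10% Pd/C, EtOAc, rt
Reagents that add atoms: none
Why: Palladium-catalysed hydrogenolysis cleaves the benzyl ester and the benzyl aryl ether under neutral conditions that should leave the acetal, the tert-butyl ester and the diaryl ether intact.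

Step 14
Reactants: 22 2-[3-(tert-butoxycarbonyl)-2-(diethoxymethyl)-4,6-dihydroxy-5-methylphenoxy]-3-hydroxy-4-methoxy-6-methylbenzoic acid
Product: 23 tert-butyl 6-(diethoxymethyl)-4,8-dihydroxy-3-methoxy-1,9-dimethyl-11-oxo-11H-dibenzo[b,e][1,4]dioxepine-7-carboxylate
Conditions: DCC, cat. DMAP, CH2Cl2 (about 2 mM, slow addition of 22), 0 °C to rt
Reagents that add atoms: none
Why: Carbodiimide activation of the ring A acid under high dilution (Steglich-type lactonisation) lets only the ring B hydroxyl ortho to the ether bridge reach the acyl group intramolecularly, closing the seven-membered depsidone lactone as in classical depsidone syntheses.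

Step 15
Reactants: 23 tert-butyl 6-(diethoxymethyl)-4,8-dihydroxy-3-methoxy-1,9-dimethyl-11-oxo-11H-dibenzo[b,e][1,4]dioxepine-7-carboxylate
Product: 25 rac-1,4,11-trihydroxy-10-methoxy-5,8-dimethyl-1H-isobenzofuro[4,5-b][1,4]benzodioxepine-3,7-dione, via formyl acid 24 (not isolated)
Conditions: TFA/CH2Cl2/H2O (10:10:1), 0 °C to rt
Reagents that add atoms: water, O
Why: Aqueous trifluoroacetic acid cleaves the tert-butyl ester (loss of isobutene) and hydrolyses the diethyl acetal, and the resulting ortho-formylbenzoic acid closes to the five-membered lactol by ring–chain tautomerism, necessarily as the racemate.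

Step 16
Reactants: 25 rac-1,4,11-trihydroxy-10-methoxy-5,8-dimethyl-1H-isobenzofuro[4,5-b][1,4]benzodioxepine-3,7-dione
Product: 26 (1R)-4,11-dihydroxy-10-methoxy-5,8-dimethyl-3,7-dioxo-1,3-dihydro-7H-isobenzofuro[4,5-b][1,4]benzodioxepin-1-yl acetate
Conditions: vinyl acetate, immobilised Candida antarctica lipase B (or the (R)-selective lipase found by screening), dry THF, 35 °C
Reagents that add atoms: vinyl acetate, C=COC(C)=O
Why: Lipase-catalysed acetylation acts on one lactol enantiomer while the two interconvert through the open formyl acid, a dynamic kinetic resolution known for cyclic hemiacylals, and the (R) configuration is set by the chiral active site of the enzyme selected for that preference.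

Step 17
Reactants: 26 (1R)-4,11-dihydroxy-10-methoxy-5,8-dimethyl-3,7-dioxo-1,3-dihydro-7H-isobenzofuro[4,5-b][1,4]benzodioxepin-1-yl acetate
Product: 27 (1R)-1,4,11-trihydroxy-10-methoxy-5,8-dimethyl-1H-isobenzofuro[4,5-b][1,4]benzodioxepine-3,7-dione (target CNP0211607.1)
Conditions: n-BuOH, the lipase of step 16, dry 2-methyltetrahydrofuran, 0–5 °C; filtration and cold evaporation
Reagents that add atoms: none
Why: Lipase-catalysed alcoholysis breaks the acyl–oxygen bond of the acetate and not the C–O bond at the stereocentre, so the (R) configuration is retained, the same enzyme again favours the (R) substrate, and neutral, cold, aprotic conditions should suppress ring–chain epimerisation of the released lactol.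

Compound list
1 | creosol (2-methoxy-4-methylphenol) | COc1cc(C)ccc1O | starting material
2 | 2-hydroxy-3-methoxy-5-methylbenzaldehyde | COc1cc(C)cc(C=O)c1O | intermediate
3 | 2-(benzyloxy)-3-methoxy-5-methylbenzaldehyde | COc1cc(C)cc(C=O)c1OCc1ccccc1 | intermediate
4 | 2-(benzyloxy)-3-methoxy-5-methylphenyl formate | COc1cc(C)cc(OC=O)c1OCc1ccccc1 | intermediate
5 | 2-(benzyloxy)-3-methoxy-5-methylphenol | COc1cc(C)cc(O)c1OCc1ccccc1 | intermediate
6 | 3-(benzyloxy)-2-hydroxy-4-methoxy-6-methylbenzaldehyde | COc1cc(C)c(C=O)c(O)c1OCc1ccccc1 | intermediate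
7 | 3-(benzyloxy)-2-hydroxy-4-methoxy-6-methylbenzoic acid | COc1cc(C)c(C(=O)O)c(O)c1OCc1ccccc1 | intermediate
8 | benzyl 3-(benzyloxy)-2-hydroxy-4-methoxy-6-methylbenzoate (ring A salicylate) | COc1cc(C)c(C(=O)OCc2ccccc2)c(O)c1OCc1ccccc1 | intermediate
9 | methyl 2-methyl-3-oxobutanoate | COC(=O)C(C)C(C)=O | starting material
10 | methyl 2-bromo-2-methyl-3-oxobutanoate | COC(=O)C(C)(Br)C(C)=O | intermediate
11 | methyl 4-bromo-2-methyl-3-oxobutanoate (racemic) | COC(=O)C(C)C(=O)CBr | intermediate
12 | benzyl 3-(benzyloxy)-4-methoxy-2-(4-methoxy-3-methyl-2,4-dioxobutoxy)-6-methylbenzoate (racemic keto ester) | COc1cc(C)c(C(=O)OCc2ccccc2)c(OCC(=O)C(C)C(=O)OC)c1OCc1ccccc1 | intermediate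
13 | benzyl 3-(benzyloxy)-4-methoxy-2-{[4-methoxy-3-methyl-4-oxo-2-(trimethylsilyloxy)but-2-en-1-yl]oxy}-6-methylbenzoate (alkene geometry not controlled) | COc1cc(C)c(C(=O)OCc2ccccc2)c(OCC(O[Si](C)(C)C)=C(C)C(=O)OC)c1OCc1ccccc1 | intermediate
14 | lithium dienolate of 13 (lithium 1-methoxy-2-methyl-4-aryloxy-3-(trimethylsilyloxy)buta-1,3-dien-1-olate) | COc1cc(C)c(C(=O)OCc2ccccc2)c(OC=C(O[Si](C)(C)C)C(C)=C(OC)O[Li])c1OCc1ccccc1 | intermediate
15 | benzyl 3-(benzyloxy)-4-methoxy-2-{[4-methoxy-3-methyl-2,4-bis(trimethylsilyloxy)buta-1,3-dien-1-yl]oxy}-6-methylbenzoate (drawn 1Z,3Z; geometry is lost on aromatisation) | COc1cc(C)c(C(=O)OCc2ccccc2)c(O/C=C(O[Si](C)(C)C)/C(C)=C(/OC)O[Si](C)(C)C)c1OCc1ccccc1 | intermediate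
16 | 3,3-diethoxyprop-1-yne | C#CC(OCC)OCC | starting material
17 | (3,3-diethoxyprop-1-yn-1-yl)lithium | [Li]C#CC(OCC)OCC | intermediate
18 | tert-butyl 4,4-diethoxybut-2-ynoate | CCOC(OCC)C#CC(=O)OC(C)(C)C | intermediate
19 | tert-butyl 3-(ring A aryloxy)-2-(diethoxymethyl)-6-methoxy-5-methyl-4,6-bis(trimethylsilyloxy)cyclohexa-1,4-diene-1-carboxylate (mixture of diastereomers) | COC1(O[Si](C)(C)C)C(C)=C(O[Si](C)(C)C)C(Oc2c(OCc3ccccc3)c(OC)cc(C)c2C(=O)OCc2ccccc2)C(C(OCC)OCC)=C1C(=O)OC(C)(C)C | intermediate
20 | benzyl 3-(benzyloxy)-2-[3-(tert-butoxycarbonyl)-2-(diethoxymethyl)-5-methyl-4,6-bis(trimethylsilyloxy)phenoxy]-4-methoxy-6-methylbenzoate | COc1cc(C)c(C(=O)OCc2ccccc2)c(Oc2c(O[Si](C)(C)C)c(C)c(O[Si](C)(C)C)c(C(=O)OC(C)(C)C)c2C(OCC)OCC)c1OCc1ccccc1 | intermediate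
21 | benzyl 3-(benzyloxy)-2-[3-(tert-butoxycarbonyl)-2-(diethoxymethyl)-4,6-dihydroxy-5-methylphenoxy]-4-methoxy-6-methylbenzoate | COc1cc(C)c(C(=O)OCc2ccccc2)c(Oc2c(O)c(C)c(O)c(C(=O)OC(C)(C)C)c2C(OCC)OCC)c1OCc1ccccc1 | intermediate
22 | 2-[3-(tert-butoxycarbonyl)-2-(diethoxymethyl)-4,6-dihydroxy-5-methylphenoxy]-3-hydroxy-4-methoxy-6-methylbenzoic acid | COc1cc(C)c(C(=O)O)c(Oc2c(O)c(C)c(O)c(C(=O)OC(C)(C)C)c2C(OCC)OCC)c1O | intermediate
23 | tert-butyl 6-(diethoxymethyl)-4,8-dihydroxy-3-methoxy-1,9-dimethyl-11-oxo-11H-dibenzo[b,e][1,4]dioxepine-7-carboxylate | COc1cc(C)c2c(c1O)Oc1c(c(C)c(O)c(C(=O)OC(C)(C)C)c1C(OCC)OCC)OC2=O | intermediate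
24 | 6-formyl-4,8-dihydroxy-3-methoxy-1,9-dimethyl-11-oxo-11H-dibenzo[b,e][1,4]dioxepine-7-carboxylic acid | COc1cc(C)c2c(c1O)Oc1c(c(C)c(O)c(C(=O)O)c1C=O)OC2=O | intermediate
25 | rac-1,4,11-trihydroxy-10-methoxy-5,8-dimethyl-1H-isobenzofuro[4,5-b][1,4]benzodioxepine-3,7-dione (racemic lactol) | COc1cc(C)c2c(c1O)Oc1c(c(C)c(O)c3c1C(O)OC3=O)OC2=O | intermediate
26 | (1R)-4,11-dihydroxy-10-methoxy-5,8-dimethyl-3,7-dioxo-1,3-dihydro-7H-isobenzofuro[4,5-b][1,4]benzodioxepin-1-yl acetate | COc1cc(C)c2c(c1O)Oc1c(c(C)c(O)c3c1[C@H](OC(C)=O)OC3=O)OC2=O | intermediate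
27 | (1R)-1,4,11-trihydroxy-10-methoxy-5,8-dimethyl-1H-isobenzofuro[4,5-b][1,4]benzodioxepine-3,7-dione; depsidone whose ring A carries OH (next to the ether oxygen), OCH3, H and CH3, and whose ring B carries CH3 between the depside oxygen and a phenol plus a fused lactone with C=O beside that phenol and (R)-CH(OH) beside the ether carbon | COc1cc(C)c2c(c1O)Oc1c(c(C)c(O)c3c1[C@H](O)OC3=O)OC2=O | target

Total step count: 17. Longest linear sequence: 15 steps (steps 1–6, 8–10, 12–17); steps 7 and 11 are one-step side branches.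

Steps most likely to fail

Step 12. The thermal cycloaddition between two congested carbons may be slower than desilylation or decomposition of the diene, or the mixed ketal may lose trimethylsilanol instead of methanol. The fallback closes the same two bonds by a polar, stepwise Michael–Dieckmann benzannulation, the open-chain counterpart of the Staunton–Weinreb annulation. It sets out from 13: lithium dienolate 14 (LiN(i-Pr)2, THF, −78 °C) is not silylated but treated with 18. Attack of its gamma-carbon on the ynoate beta-carbon gives an allenolate, whose alpha-carbon closes onto the methyl ester with loss of lithium methoxide. Tautomerisation should give the monosilylated resorcinol benzyl 3-(benzyloxy)-2-[3-(tert-butoxycarbonyl)-2-(diethoxymethyl)-4-hydroxy-5-methyl-6-(trimethylsilyloxy)phenoxy]-4-methoxy-6-methylbenzoate F1, and buffered Bu4NF returns the route to 21. Only methoxide can leave in this mode, and no heating is involved.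

Step 16. The enzyme may discriminate poorly between the lactol enantiomers of this bulky polyphenol, or lactol epimerisation may be too slow to keep the resolution dynamic. The fallback replaces enzymatic stereoselection by physical resolution. It sets out from 25: peracetylation (Ac2O, pyridine, 0 °C) gives racemic 4,11-diacetoxy-10-methoxy-5,8-dimethyl-3,7-dioxo-1,3-dihydro-7H-isobenzofuro[4,5-b][1,4]benzodioxepin-1-yl acetate F2, a configurationally fixed acylal. Preparative chromatography on an amylose tris(3,5-dimethylphenylcarbamate) stationary phase should deliver the (1R)-triacetate F3. Lipase-catalysed alcoholysis with excess n-butanol under the conditions of step 17, with a lipase chosen only for activity, then removes all three acetyl groups and comes back at 27. The (1S)-triacetate can be deacetylated the same way and re-equilibrated to 25 with a trace of Et3N for recycling.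

Step 8. The bromo keto ester may be consumed by its own enolate (self-alkylation or cyclisation to a tetronate) faster than the hindered, hydrogen-bonded phenoxide is alkylated. The fallback installs the keto ester in stages and needs neither step 7 nor 11. It sets out from 8: alkylation with tert-butyl bromoacetate (K2CO3, DMF) gives benzyl 3-(benzyloxy)-2-(2-tert-butoxy-2-oxoethoxy)-4-methoxy-6-methylbenzoate F4. TFA in CH2Cl2 frees {2-[(benzyloxy)carbonyl]-6-(benzyloxy)-5-methoxy-3-methylphenoxy}acetic acid F5. 1,1'-Carbonyldiimidazole converts it into the acyl imidazolide benzyl 3-(benzyloxy)-2-[2-(imidazol-1-yl)-2-oxoethoxy]-4-methoxy-6-methylbenzoate F6. Masamune–Brooks homologation with the magnesium enolate of potassium methyl methylmalonate (MgCl2, Et3N, THF), with decarboxylation, comes back at 12.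

Further compounds
F1 | step 12 | benzyl 3-(benzyloxy)-2-[3-(tert-butoxycarbonyl)-2-(diethoxymethyl)-4-hydroxy-5-methyl-6-(trimethylsilyloxy)phenoxy]-4-methoxy-6-methylbenzoate | COc1cc(C)c(C(=O)OCc2ccccc2)c(Oc2c(O[Si](C)(C)C)c(C)c(O)c(C(=O)OC(C)(C)C)c2C(OCC)OCC)c1OCc1ccccc1
F2 | step 16 | racemic 4,11-diacetoxy-10-methoxy-5,8-dimethyl-3,7-dioxo-1,3-dihydro-7H-isobenzofuro[4,5-b][1,4]benzodioxepin-1-yl acetate | COc1cc(C)c2c(c1OC(C)=O)Oc1c(c(C)c(OC(C)=O)c3c1C(OC(C)=O)OC3=O)OC2=O
F3 | step 16 | (1R)-4,11-diacetoxy-10-methoxy-5,8-dimethyl-3,7-dioxo-1,3-dihydro-7H-isobenzofuro[4,5-b][1,4]benzodioxepin-1-yl acetate | COc1cc(C)c2c(c1OC(C)=O)Oc1c(c(C)c(OC(C)=O)c3c1[C@H](OC(C)=O)OC3=O)OC2=O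
F4 | step 8 | benzyl 3-(benzyloxy)-2-(2-tert-butoxy-2-oxoethoxy)-4-methoxy-6-methylbenzoate | COc1cc(C)c(C(=O)OCc2ccccc2)c(OCC(=O)OC(C)(C)C)c1OCc1ccccc1
F5 | step 8 | {2-[(benzyloxy)carbonyl]-6-(benzyloxy)-5-methoxy-3-methylphenoxy}acetic acid | COc1cc(C)c(C(=O)OCc2ccccc2)c(OCC(=O)O)c1OCc1ccccc1
F6 | step 8 | benzyl 3-(benzyloxy)-2-[2-(imidazol-1-yl)-2-oxoethoxy]-4-methoxy-6-methylbenzoate | COc1cc(C)c(C(=O)OCc2ccccc2)c(OCC(=O)n2ccnc2)c1OCc1ccccc1
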